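**Plan**

Lignan numbering is used: C7/C7' are the benzylic CH2 groups, C8 is the CH, C8' is the tertiary carbinol carbon, and C9/C9' are the hydroxymethyl carbons.
Retrosynthesis: once the phenol groups and the C8'–O group are deprotected, C9 and C9' are joined, so the chain C9–C8–C8'–C9' becomes a cyclobutanone (C9 = C=O, C9' = α-carbon). This vicinal pair of one-carbon branches on C8 and on the oxygen-bearing C8' is the feature that invites a ketene [2+2].
Cutting C8–C9 and C8'–C9' of that ring gives dichloroketene and a Z-enol ether of 1,4-diarylbutan-2-one with its oxygen on C8'. Cutting C8'–C7' and C8–C7 then leaves an alkoxyacetylide (C8 and C8' from trichloroethylene) and two molecules of one vanillin-derived benzylic bromide.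
Forward: bromide, alkynyl ether by C8–C7 alkylation, syn-hydrostannation, C8'–C7' coupling, closure of the only ring (the cyclobutanone), dechlorination, opening of that ring at C9–C9' through a silyl enol ether and ozone, reduction, deprotection.
Stereochemistry: the Z geometry (syn H–Sn addition, retentive coupling) is translated by suprafacial cycloaddition into the C8/C8' relative configuration. The absolute sense comes from the (S)-1-(2,4,6-triisopropylphenyl)ethyl group on the enol oxygen, which also masks the tertiary alcohol until the ring is gone.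

Key step: step 7

Assumption: the sense of facial induction established for α-unsubstituted Z-enol ethers of this alcohol is taken to hold for the α-benzylated enol ether; if it proved opposite, the equally available (R)-alcohol would be carried through the same steps.

**Step 1**
Reactants: 1 vanillin
Product: 2 4-(benzyloxy)-3-methoxybenzaldehyde
Conditions: BnBr, K2CO3, DMF, rt
Reagents that add atoms: benzyl bromide, BrCc1ccccc1
Why: Williamson etherification of the acidic phenol should be clean, and the benzyl ether tolerates the organolithium, zinc, hydride and brief acid treatments ahead while leaving by hydrogenolysis at the end.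

**Step 2**
Reactants: 2 4-(benzyloxy)-3-methoxybenzaldehyde
Product: 3 [4-(benzyloxy)-3-methoxyphenyl]methanol
Conditions: NaBH4, MeOH, 0 °C
Reagents that add atoms: none
Why: Borohydride reduction of an aromatic aldehyde is chemoselective and touches neither ether.

**Step 3**
Reactants: 3 [4-(benzyloxy)-3-methoxyphenyl]methanol
Product: 4 4-(benzyloxy)-3-methoxybenzyl bromide
Conditions: PBr3, Et2O, 0 °C
Reagents that add atoms: phosphorus tribromide, BrP(Br)Br
Why: Bromination of a primary benzylic alcohol with PBr3 (SN2 on the phosphite ester) is fast at 0 °C, and the electron-rich bromide is used soon after it is made.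

**Step 4**
Reactants: 5 (S)-1-(2,4,6-triisopropylphenyl)ethanol; 6 trichloroethylene; 4 4-(benzyloxy)-3-methoxybenzyl bromide
Product: 11 1-(benzyloxy)-2-methoxy-4-{3-[(1S)-1-(2,4,6-triisopropylphenyl)ethoxy]prop-2-yn-1-yl}benzene, via potassium alkoxide 7 (not isolated), via dichlorovinyl ether 8 (not isolated), via chloroalkynyl ether 9 (not isolated), via lithium alkynyl ether 10 (not isolated)
Conditions: KH, THF, 0 °C to rt; 6, −50 °C to rt; n-BuLi (2.1 equiv), −78 to −40 °C; 4, HMPA, −78 °C to rt
Reagents that add atoms: none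
Why: This is the one-flask alkynyl ether synthesis from an alcohol (vinylic substitution of trichloroethylene by the alkoxide, loss of HCl and chlorine–lithium exchange with n-BuLi, then SN2 alkylation of the lithium alkoxyacetylide by the reactive benzylic bromide), and the carbinol C–O bond is never broken, so the (S) centre is retained.

**Step 5**
Reactants: 11 alkynyl ether
Product: 12 tributyl{(1E)-3-[4-(benzyloxy)-3-methoxyphenyl]-1-[(1S)-1-(2,4,6-triisopropylphenyl)ethoxy]prop-1-en-1-yl}stannane
Conditions: Bu3SnH (slow addition), Pd(PPh3)4 (2 mol %), THF, 0 °C to rt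
Reagents that add atoms: tributyltin hydride, CCCC[SnH](CCCC)CCCC
Why: Hydrostannation catalysed by zerovalent palladium adds H and Sn to the same side of the alkyne and, as with other heteroatom-substituted alkynes, places tin on the heteroatom-bearing carbon (C8'), which fixes C7 cis to oxygen.

**Step 6**
Reactants: 12 (E)-α-stannyl enol ether; 4 4-(benzyloxy)-3-methoxybenzyl bromide
Product: 13 (Z)-1,4-bis[4-(benzyloxy)-3-methoxyphenyl]but-2-en-2-yl (S)-1-(2,4,6-triisopropylphenyl)ethyl ether
Conditions: Pd2(dba)3 (2.5 mol %), AsPh3 (10 mol %), i-Pr2NEt (0.2 equiv), THF, 50 °C; Et3N-deactivated silica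
Reagents that add atoms: none
Why: Stille coupling of an α-alkoxyalkenylstannane with a benzylic bromide forms C8'–C7' with retention of alkene geometry, so the Z-enol ether (C7 cis to O, trans to C7') should result, and strictly acid-free handling prevents migration of the double bond into conjugation.

**Step 7**
Reactants: 13 (Z)-enol ether; 14 trichloroacetyl chloride
Product: 16 (3S,4R)-3,4-bis[4-(benzyloxy)-3-methoxybenzyl]-2,2-dichloro-3-[(1S)-1-(2,4,6-triisopropylphenyl)ethoxy]cyclobutan-1-one, via dichloroketene 15 (not isolated)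
Conditions: 14 (slow addition), Zn–Cu, DME (additive), Et2O, rt; filtration, aq NaHCO3, used crude
Reagents that add atoms: none
Why: Zn–Cu strips two chlorines from 14 to give dichloroketene 15, whose electrophilic carbonyl carbon (the future C9) bonds to the nucleophilic C8 of the enol ether while its CCl2 carbon (the future C9') bonds to the oxygen-stabilised C8', so the polarity of both partners fixes the regiochemistry. The ring C8–C9–C9'–C8' closes in one intermolecular [π2s + π2a] ketene–alkene cycloaddition that is concerted but strongly asynchronous (C8–C9 leads), suprafacial on the enol ether and antarafacial on the ketene. The closest known reaction type is the dichloroketene cycloaddition to Z-1-alkenyl ethers of this same alcohol, together with dichloroketene additions to trisubstituted alkyl and silyl enol ethers of ketones. Since both bonds form on one face of the alkene, the Z geometry is carried into the ring, which places the C8 benzyl group cis to the alkoxy group and trans to the C8' benzyl group, the relative configuration of the target. The absolute configuration of C8 and C8' is set together by the auxiliary: the s-cis O–C8' rotamer is excluded by C7, and in the s-trans rotamer the carbinol C–H lies in the alkene plane beside C7'H2, the triisopropylphenyl group covers one face and the ketene enters past the methyl group, which for the (S)-alcohol leads to (3S,4R)-16 (8S,8'S in the target). The step needs facial selectivity, retention of alkene geometry and ring closure in preference to proton loss or bond rotation in a zwitterion, and these are served by the locked rotamer, the weakly polar ether medium, slow generation of the ketene and complexation of ZnCl2 by DME.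

**Step 8**
Reactants: 16 dichlorocyclobutanone
Product: 17 (2R,3R)-2,3-bis[4-(benzyloxy)-3-methoxybenzyl]-3-[(1S)-1-(2,4,6-triisopropylphenyl)ethoxy]cyclobutan-1-one
Conditions: Zn–Cu, NH4Cl (sat.), MeOH, rt
Reagents that add atoms: none
Why: Reductive dechlorination of α,α-dichlorocyclobutanones by zinc in a buffered protic medium is standard also for 3-alkoxy members, because the zinc enolate is protonated faster than it expels alkoxide, and the mild buffer leaves the enolisable C8 centre and the acid-labile ether alone.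

**Step 9**
Reactants: 17 cyclobutanone
Product: 19 {[(3R,4R)-3,4-bis[4-(benzyloxy)-3-methoxybenzyl]-3-[(1S)-1-(2,4,6-triisopropylphenyl)ethoxy]cyclobut-1-en-1-yl]oxy}trimethylsilane, via lithium enolate 18 (not isolated)
Conditions: LDA, TMSCl (present from the start), THF, −78 °C; Et3N, pentane, aq NaHCO3
Reagents that add atoms: chlorotrimethylsilane, C[Si](C)(C)Cl
Why: Kinetic enolisation with a hindered amide base removes a proton from the C9' methylene rather than the C8 methine, and internal-quench silyl enol ether formation traps the enolate at −78 °C before β-elimination of the alkoxide or equilibration can set in.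

**Step 10**
Reactants: 19 silyl enol ether
Product: 21 (2R,3S)-2,3-bis[4-(benzyloxy)-3-methoxybenzyl]-4-oxo-3-[(1S)-1-(2,4,6-triisopropylphenyl)ethoxy]butanoic acid, via trimethylsilyl ester 20 (not isolated)
Conditions: O3 (to Sudan Red 7B end point), CH2Cl2, −78 °C; Me2S, −78 °C to rt; H2O
Reagents that add atoms: ozone, [O-][O+]=O
Why: Ozonolysis of a silyl enol ether cleaves C9=C9' into a silyl ester and an aldehyde, the strained and very electron-rich alkene reacts far faster than the dialkoxyarenes or benzyl ethers so that dosing ozone to a dye end point keeps them intact, and neither new carbonyl group endangers a stereocentre (C8' bears no hydrogen, C8 is α only to a carboxyl group).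

**Step 11**
Reactants: 21 aldehydo acid
Product: 22 (2S,3S)-2,3-bis[4-(benzyloxy)-3-methoxybenzyl]-2-[(1S)-1-(2,4,6-triisopropylphenyl)ethoxy]butane-1,4-diol
Conditions: LiAlH4, THF, 0 °C to rt; Rochelle salt work-up
Reagents that add atoms: none
Why: Hydride reduction with LiAlH4 takes the carboxylic acid and the aldehyde (or their hydroxylactone tautomer) to the two primary alcohols without touching ethers or stereocentres.

**Step 12**
Reactants: 22 diol
Product: 23 (2S,3S)-2,3-bis[4-(benzyloxy)-3-methoxybenzyl]butane-1,2,4-triol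
Conditions: CF3CO2H, CH2Cl2, 0 °C; aq NaHCO3
Reagents that add atoms: none
Why: Acidolysis of the ether (SN1/E1) ionises the secondary benzylic carbon of the auxiliary, whose cation is far better stabilised than one at C8' flanked by two oxygenated carbons, so the C8'–O bond and its configuration are kept and the auxiliary leaves as the styrene.

**Step 13**
Reactants: 23 triol dibenzyl ether
Product: 24 (−)-carinol, (2S,3S)-2,3-bis(4-hydroxy-3-methoxybenzyl)butane-1,2,4-triol
Conditions: H2 (1 atm), Pd/C, EtOH–EtOAc, rt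
Reagents that add atoms: none
Why: Catalytic hydrogenolysis removes both aryl benzyl ethers, and since the molecule holds no other benzylic C–O bond the triol core is inert.

**Compound list**

1 | vanillin | COc1cc(C=O)ccc1O | starting material
2 | 4-(benzyloxy)-3-methoxybenzaldehyde | COc1cc(C=O)ccc1OCc1ccccc1 | intermediate
3 | [4-(benzyloxy)-3-methoxyphenyl]methanol | COc1cc(CO)ccc1OCc1ccccc1 | intermediate
4 | 4-(benzyloxy)-3-methoxybenzyl bromide | COc1cc(CBr)ccc1OCc1ccccc1 | intermediate
5 | (S)-1-(2,4,6-triisopropylphenyl)ethanol | C[C@H](O)c1c(C(C)C)cc(C(C)C)cc1C(C)C | starting material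
6 | trichloroethylene | ClC=C(Cl)Cl | starting material
7 | potassium (S)-1-(2,4,6-triisopropylphenyl)ethoxide | C[C@H]([O-])c1c(C(C)C)cc(C(C)C)cc1C(C)C.[K+] | intermediate
8 | (E)-1,2-dichlorovinyl (S)-1-(2,4,6-triisopropylphenyl)ethyl ether | Cl/C=C(Cl)\O[C@@H](C)c1c(C(C)C)cc(C(C)C)cc1C(C)C | intermediate
9 | chloroethynyl (S)-1-(2,4,6-triisopropylphenyl)ethyl ether | ClC#CO[C@@H](C)c1c(C(C)C)cc(C(C)C)cc1C(C)C | intermediate
10 | lithium [(S)-1-(2,4,6-triisopropylphenyl)ethoxy]acetylide | [Li]C#CO[C@@H](C)c1c(C(C)C)cc(C(C)C)cc1C(C)C | intermediate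
11 | 1-(benzyloxy)-2-methoxy-4-{3-[(1S)-1-(2,4,6-triisopropylphenyl)ethoxy]prop-2-yn-1-yl}benzene | COc1cc(CC#CO[C@@H](C)c2c(C(C)C)cc(C(C)C)cc2C(C)C)ccc1OCc1ccccc1 | intermediate
12 | tributyl{(1E)-3-[4-(benzyloxy)-3-methoxyphenyl]-1-[(1S)-1-(2,4,6-triisopropylphenyl)ethoxy]prop-1-en-1-yl}stannane (Sn trans to C7) | COc1cc(C/C=C(/[Sn](CCCC)(CCCC)CCCC)O[C@@H](C)c2c(C(C)C)cc(C(C)C)cc2C(C)C)ccc1OCc1ccccc1 | intermediate
13 | (Z)-1,4-bis[4-(benzyloxy)-3-methoxyphenyl]but-2-en-2-yl (S)-1-(2,4,6-triisopropylphenyl)ethyl ether | COc1cc(C/C=C(O[C@@H](C)c2c(C(C)C)cc(C(C)C)cc2C(C)C)/Cc2ccc(OCc3ccccc3)c(OC)c2)ccc1OCc1ccccc1 | intermediate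
14 | trichloroacetyl chloride | ClC(Cl)(Cl)C(Cl)=O | starting material
15 | dichloroketene | ClC(Cl)=C=O | intermediate
16 | (3S,4R)-3,4-bis[4-(benzyloxy)-3-methoxybenzyl]-2,2-dichloro-3-[(1S)-1-(2,4,6-triisopropylphenyl)ethoxy]cyclobutan-1-one | COc1cc(C[C@H]2C(=O)C(Cl)(Cl)[C@]2(O[C@@H](C)c2c(C(C)C)cc(C(C)C)cc2C(C)C)Cc2ccc(OCc3ccccc3)c(OC)c2)ccc1OCc1ccccc1 | intermediate
17 | (2R,3R)-2,3-bis[4-(benzyloxy)-3-methoxybenzyl]-3-[(1S)-1-(2,4,6-triisopropylphenyl)ethoxy]cyclobutan-1-one | COc1cc(C[C@H]2C(=O)C[C@]2(O[C@@H](C)c2c(C(C)C)cc(C(C)C)cc2C(C)C)Cc2ccc(OCc3ccccc3)c(OC)c2)ccc1OCc1ccccc1 | intermediate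
18 | lithium enolate of 17 towards C9' | [Li+].COc1cc(C[C@H]2C([O-])=C[C@]2(O[C@@H](C)c2c(C(C)C)cc(C(C)C)cc2C(C)C)Cc2ccc(OCc3ccccc3)c(OC)c2)ccc1OCc1ccccc1 | intermediate
19 | {[(3R,4R)-3,4-bis[4-(benzyloxy)-3-methoxybenzyl]-3-[(1S)-1-(2,4,6-triisopropylphenyl)ethoxy]cyclobut-1-en-1-yl]oxy}trimethylsilane | COc1cc(C[C@H]2C(O[Si](C)(C)C)=C[C@]2(O[C@@H](C)c2c(C(C)C)cc(C(C)C)cc2C(C)C)Cc2ccc(OCc3ccccc3)c(OC)c2)ccc1OCc1ccccc1 | intermediate
20 | trimethylsilyl ester of 21 | COc1cc(C[C@@H](C(=O)O[Si](C)(C)C)[C@](O[C@@H](C)c2c(C(C)C)cc(C(C)C)cc2C(C)C)(C=O)Cc2ccc(OCc3ccccc3)c(OC)c2)ccc1OCc1ccccc1 | intermediate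
21 | (2R,3S)-2,3-bis[4-(benzyloxy)-3-methoxybenzyl]-4-oxo-3-[(1S)-1-(2,4,6-triisopropylphenyl)ethoxy]butanoic acid | COc1cc(C[C@@H](C(=O)O)[C@](O[C@@H](C)c2c(C(C)C)cc(C(C)C)cc2C(C)C)(C=O)Cc2ccc(OCc3ccccc3)c(OC)c2)ccc1OCc1ccccc1 | intermediate
22 | (2S,3S)-2,3-bis[4-(benzyloxy)-3-methoxybenzyl]-2-[(1S)-1-(2,4,6-triisopropylphenyl)ethoxy]butane-1,4-diol | COc1cc(C[C@@H](CO)[C@](O[C@@H](C)c2c(C(C)C)cc(C(C)C)cc2C(C)C)(CO)Cc2ccc(OCc3ccccc3)c(OC)c2)ccc1OCc1ccccc1 | intermediate
23 | (2S,3S)-2,3-bis[4-(benzyloxy)-3-methoxybenzyl]butane-1,2,4-triol | COc1cc(C[C@@H](CO)[C@](O)(CO)Cc2ccc(OCc3ccccc3)c(OC)c2)ccc1OCc1ccccc1 | intermediate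
24 | (−)-carinol, (2S,3S)-2,3-bis(4-hydroxy-3-methoxybenzyl)butane-1,2,4-triol | COc1cc(C[C@@H](CO)[C@](O)(CO)Cc2ccc(O)c(OC)c2)ccc1O | target

**Count**

Total steps: 13. Longest linear sequence: 13 steps (1 to 24); counted from the auxiliary alcohol 5 the sequence is 10 steps.

**Steps most likely to fail**

**Step 7.** Crowding at the fully substituted C8' may slow the cycloaddition. Several processes could then compete:
- Lewis-acid-induced migration of the double bond
- proton loss or bond rotation in a zwitterionic intermediate, which would lose the Z information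
- erosion of facial selectivity

The fallback gives up the ring and takes both stereocentres from the chiral pool. It sets out from 4 and comes back at 23.

Purchased diethyl (S)-malate F1 is converted into its alkoxide–enolate dianion (LiHMDS, 2 equiv, THF, −78 °C) and alkylated with 4. By the established anti preference of such dianions this should give diethyl (2S,3R)-3-[4-(benzyloxy)-3-methoxybenzyl]-2-hydroxybutanedioate F2.

Saponification (KOH, aq EtOH) gives (2S,3R)-3-[4-(benzyloxy)-3-methoxybenzyl]-2-hydroxybutanedioic acid F3. Acetalisation with pivalaldehyde (cat. TsOH, CH2Cl2, water removal) gives the cis-dioxolanone (2R)-3-[4-(benzyloxy)-3-methoxyphenyl]-2-[(2S,4S)-2-tert-butyl-5-oxo-1,3-dioxolan-4-yl]propanoic acid F4.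

The carboxylate–enolate dianion of F4 (LiHMDS, 2 equiv, −78 °C) is benzylated by a second portion of 4, anti to the tert-butyl group. The benzyl group therefore takes the place of the C8' hydrogen with overall retention (self-regeneration of the stereocentre). The product is (2R)-3-[4-(benzyloxy)-3-methoxyphenyl]-2-{(2S,4S)-4-[4-(benzyloxy)-3-methoxybenzyl]-2-tert-butyl-5-oxo-1,3-dioxolan-4-yl}propanoic acid F5. LiAlH4 reduces both carboxyl carbons and releases the acetal to give 23.

**Step 9.** Shielding of the neopentyl-type C9' methylene by the auxiliary may slow deprotonation. Competing deprotonation at C8, or β-elimination of the alkoxide on warming, could then take over.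

The fallback generates the enolate regiospecifically by halogen–metal exchange instead of deprotonation. It sets out from 16 (skipping step 8) and comes back at 22.

n-BuLi (1.05 equiv, THF, −78 °C) exchanges one chlorine of 16 to give the lithium 2-chloroenolate F6. TMSCl traps it as {[(3S,4R)-3,4-bis[4-(benzyloxy)-3-methoxybenzyl]-2-chloro-3-[(1S)-1-(2,4,6-triisopropylphenyl)ethoxy]cyclobut-1-en-1-yl]oxy}trimethylsilane F7.

Ozonolysis (O3, CH2Cl2, −78 °C; Me2S) gives a silyl ester next to an acid chloride. These close to (3S,4R)-3,4-bis[4-(benzyloxy)-3-methoxybenzyl]-3-[(1S)-1-(2,4,6-triisopropylphenyl)ethoxy]oxolane-2,5-dione F8. LiAlH4 reduces this anhydride to 22.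

**Step 5.** The bulk of the auxiliary may divert tin to C8. Protodestannylation during isolation and sluggish transmetalation in step 6 would add to the loss.

The fallback builds the C8=C8' bond itself by ester alkylidenation. It sets out from 5 and 4 and comes back at 13.

Alcohol 5 is esterified (DCC, DMAP, CH2Cl2) with purchased [4-(benzyloxy)-3-methoxyphenyl]acetic acid F9 to give (S)-1-(2,4,6-triisopropylphenyl)ethyl [4-(benzyloxy)-3-methoxyphenyl]acetate F10. Bromide 4 is alkylated with LiCHBr2 (CH2Br2, LDA, THF, −90 °C) to give 1-(benzyloxy)-4-(2,2-dibromoethyl)-2-methoxybenzene F11.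

Takai–Utimoto alkylidenation of F10 with F11 (TiCl4, Zn, TMEDA, cat. PbCl2, THF, rt) is non-basic and inherently Z-selective for esters. It should deliver 13.

**Further compounds**

F1 | step 7 | diethyl (S)-malate (purchased) | CCOC(=O)C[C@H](O)C(=O)OCC
F2 | step 7 | diethyl (2S,3R)-3-[4-(benzyloxy)-3-methoxybenzyl]-2-hydroxybutanedioate | COc1cc(C[C@@H](C(=O)OCC)[C@H](O)C(=O)OCC)ccc1OCc1ccccc1
F3 | step 7 | (2S,3R)-3-[4-(benzyloxy)-3-methoxybenzyl]-2-hydroxybutanedioic acid | COc1cc(C[C@@H](C(=O)O)[C@H](O)C(=O)O)ccc1OCc1ccccc1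
F4 | step 7 | (2R)-3-[4-(benzyloxy)-3-methoxyphenyl]-2-[(2S,4S)-2-tert-butyl-5-oxo-1,3-dioxolan-4-yl]propanoic acid | COc1cc(C[C@@H](C(=O)O)[C@@H]2O[C@H](C(C)(C)C)OC2=O)ccc1OCc1ccccc1
F5 | step 7 | (2R)-3-[4-(benzyloxy)-3-methoxyphenyl]-2-{(2S,4S)-4-[4-(benzyloxy)-3-methoxybenzyl]-2-tert-butyl-5-oxo-1,3-dioxolan-4-yl}propanoic acid | COc1cc(C[C@@H](C(=O)O)[C@]2(Cc3ccc(OCc4ccccc4)c(OC)c3)O[C@H](C(C)(C)C)OC2=O)ccc1OCc1ccccc1
F6 | step 9 | lithium 2-chloroenolate derived from 16 | [Li+].COc1cc(C[C@H]2C([O-])=C(Cl)[C@]2(O[C@@H](C)c2c(C(C)C)cc(C(C)C)cc2C(C)C)Cc2ccc(OCc3ccccc3)c(OC)c2)ccc1OCc1ccccc1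
F7 | step 9 | {[(3S,4R)-3,4-bis[4-(benzyloxy)-3-methoxybenzyl]-2-chloro-3-[(1S)-1-(2,4,6-triisopropylphenyl)ethoxy]cyclobut-1-en-1-yl]oxy}trimethylsilane | COc1cc(C[C@H]2C(O[Si](C)(C)C)=C(Cl)[C@]2(O[C@@H](C)c2c(C(C)C)cc(C(C)C)cc2C(C)C)Cc2ccc(OCc3ccccc3)c(OC)c2)ccc1OCc1ccccc1
F8 | step 9 | (3S,4R)-3,4-bis[4-(benzyloxy)-3-methoxybenzyl]-3-[(1S)-1-(2,4,6-triisopropylphenyl)ethoxy]oxolane-2,5-dione | COc1cc(C[C@H]2C(=O)OC(=O)[C@]2(O[C@@H](C)c2c(C(C)C)cc(C(C)C)cc2C(C)C)Cc2ccc(OCc3ccccc3)c(OC)c2)ccc1OCc1ccccc1
F9 | step 5 | [4-(benzyloxy)-3-methoxyphenyl]acetic acid (purchased) | COc1cc(CC(=O)O)ccc1OCc1ccccc1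
F10 | step 5 | (S)-1-(2,4,6-triisopropylphenyl)ethyl [4-(benzyloxy)-3-methoxyphenyl]acetate | COc1cc(CC(=O)O[C@@H](C)c2c(C(C)C)cc(C(C)C)cc2C(C)C)ccc1OCc1ccccc1
F11 | step 5 | 1-(benzyloxy)-4-(2,2-dibromoethyl)-2-methoxybenzene | COc1cc(CC(Br)Br)ccc1OCc1ccccc1
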